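Ring A is closed last, onto a fully substituted ring B. The route rests on the γ-hydroxy ketone that spans the ring fusion, C5(OH)–C4a–C8a–C1(=O) (naphthalenone numbering): a samarium ketyl generated from a C5 aldehyde adds 6-endo to C4a of a cross-conjugated dienone, which forms the C5–C4a bond of ring A and sets C5, C4a and, on protonation, C8a in one operation. The precursor is a 2-benzyloxycyclohexa-2,5-dienone that carries the quaternary C4 centre, the octenyl side chain (installed by a Claisen rearrangement with chirality transfer) and, at the future C8a, a four-carbon chain with the C8 silyloxy stereocentre and a methylidene group that later becomes the C7 methyl group.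

Key step: step 17

Remark on numbering: locants in the Why lines are those of the target named as a 4a,5,6,7,8,8a-hexahydronaphthalen-1(4H)-one (ring B = C1, C2, C3, C4, C4a, C8a; ring A = C4a, C5, C6, C7, C8, C8a); for monocyclic intermediates "future Cn" means the carbon that becomes Cn.

Remark on the chemistry: the antipode of the chromium–salen catalyst (step 2) and of the sulfonamide ligand (step 13) that delivers the drawn configuration is used; compounds 1, 3, 4 and 18 are taken as commercial.

Step 1
Reactants: 1 (E)-oct-2-en-4-one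
Product: 2 (2E,4R)-oct-2-en-4-ol
Conditions: (S)-2-methyl-CBS-oxazaborolidine (10 mol%), catecholborane (1.5 equiv), toluene, −78 °C; aqueous work-up
Reagents that add atoms: none
Why: Corey–Bakshi–Shibata reduction in which the alkenyl group takes the role of the large substituent, so that the (S)-oxazaborolidine should deliver hydride to the face that gives the (R)-carbinol.

Step 2
Reactants: 3 (E)-1-(dimethylamino)-3-silyloxybutadiene; 4 methacrolein
Product: 7 (4S)-4-(1-hydroxyallyl)-4-methylcyclohexenone, via cycloadduct aldehyde 5 (not isolated), via magnesium alkoxide 6 (not isolated)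
Conditions: [Cr(salen)]SbF6 (5 mol%; trivalent chromium; salen = N,N'-bis(3,5-di-tert-butylsalicylidene)-trans-cyclohexane-1,2-diamine dianion), 4 Å molecular sieves, CH2Cl2, −40 °C; then CH2=CHMgBr, THF, −78 °C; then 1 M aqueous HCl, THF, 0 °C
Reagents that add atoms: vinylmagnesium bromide, C=C[Mg]Br
Why: A Lewis-acid-catalysed enantioselective Diels–Alder reaction joins the amino-bearing diene terminus to the substituted carbon of the enal and sets the quaternary carbon (future C4) under control of the chiral chromium–salen complex, the Grignard reagent then adds 1,2 to the aldehyde while the ring ketone is masked as its silyl enol ether, and acid hydrolysis with β-elimination of dimethylamine releases the enone.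

Step 3
Reactants: 7 (4S)-4-(1-hydroxyallyl)-4-methylcyclohexenone
Product: 8 (4S)-4-acryloyl-4-methylcyclohexenone
Conditions: DMP (1.3 equiv), CH2Cl2, 0 °C
Reagents that add atoms: none
Why: Dess–Martin oxidation of the secondary allylic alcohol converges both carbinol epimers on the vinyl ketone and creates no stereocentre.

Step 4
Reactants: 8 (4S)-4-acryloyl-4-methylcyclohexenone
Product: 9 (4S)-4-[3-(benzyloxy)propanoyl]-4-methylcyclohexenone
Conditions: BnOH (3 equiv), PMe3 (10 mol%), THF, rt
Reagents that add atoms: benzyl alcohol, OCc1ccccc1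
Why: Phosphine-catalysed oxa-Michael addition to the unhindered terminal vinyl ketone, which should react far faster than the ring enone whose β-carbon is shielded by the quaternary carbon; no stereocentre is formed.

Step 5
Reactants: 9 (4S)-4-[3-(benzyloxy)propanoyl]-4-methylcyclohexenone
Product: 10 α'-acetoxy enone
Conditions: Mn(OAc)3·2H2O (3 equiv), benzene, reflux (water separator)
Reagents that add atoms: manganese triacetate, CC(=O)O[Mn](OC(C)=O)OC(C)=O
Why: Mn(OAc)3-mediated α'-acetoxylation of an enone through the manganese enolate of the only enolisable ring position (future C2), the saturated side-chain ketone being oxidised much more slowly; the new stereocentre is lost again in step 7.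

Step 6
Reactants: 10 α'-acetoxy enone
Product: 11 α'-hydroxy enone
Conditions: K2CO3 (0.2 equiv), MeOH, 0 °C
Reagents that add atoms: none
Why: Base-catalysed transesterification (methanolysis) of the acetate under conditions that should be too mild for retro-oxa-Michael loss of the benzyloxy group; no stereocentre changes.

Step 7
Reactants: 11 α'-hydroxy enone
Product: 12 diosphenol (2-hydroxy dienone)
Conditions: DMP (1.5 equiv), CH2Cl2, rt
Reagents that add atoms: none
Why: Dess–Martin oxidation of the α-hydroxy ketone gives the 1,2-diketone, which can enolise only toward its CH2 group (the other α-carbon is vinylic) and should therefore be obtained as the diosphenol with the enol double bond at C2–C3.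

Step 8
Reactants: 12 diosphenol (2-hydroxy dienone); 2 (2E,4R)-oct-2-en-4-ol
Product: 13 (S)-allyl enol ether
Conditions: PPh3, DIAD, toluene, 0 °C to rt
Reagents that add atoms: none
Why: Mitsunobu etherification of the acidic enol hydroxyl (O-alkylation) with inversion at the carbinol carbon, which turns the (R)-alcohol into the (S)-allyl enol ether.

Step 9
Reactants: 13 (S)-allyl enol ether
Product: 15 C3-octenyl diosphenol, via 1,2-diketone 14 (not isolated)
Conditions: toluene, 120 °C (sealed tube)
Reagents that add atoms: none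
Why: Claisen rearrangement through a chair transition state with the butyl group equatorial forms the C3–C bond suprafacially, transferring the chirality of the ether carbon to the new (R)-stereocentre of the side chain with an (E)-alkene, and the diketone re-enolises to the diosphenol.

Step 10
Reactants: 15 C3-octenyl diosphenol
Product: 16 benzyl enol ether dienone
Conditions: BnBr, K2CO3, DMF, rt
Reagents that add atoms: benzyl bromide, BrCc1ccccc1
Why: Williamson O-benzylation of the diosphenolate, C-alkylation being blocked because the enol carbon C3 is fully substituted; no stereocentre is touched.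

Step 11
Reactants: 16 benzyl enol ether dienone
Product: 17 iodo dienone
Conditions: I2 (2 equiv), pyridine, CH2Cl2, rt
Reagents that add atoms: iodine, I-I
Why: α-Iodination of the enone by conjugate addition of pyridine, iodination of the enolate and elimination, possible only at the one enone α-carbon that bears hydrogen (future C8a).

Step 12
Reactants: 18 4-(silyloxy)butanal
Product: 19 4-(silyloxy)-2-methylidenebutanal
Conditions: 37% aqueous formaldehyde, pyrrolidine (10 mol%), propionic acid (10 mol%), i-PrOH, 45 °C
Reagents that add atoms: formaldehyde, C=O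
Why: Amine-catalysed Mannich condensation with formaldehyde followed by elimination (α-methylenation of an aldehyde); no stereocentre is formed.

Step 13
Reactants: 17 iodo dienone; 19 4-(silyloxy)-2-methylidenebutanal
Product: 20 (S)-bis-allylic carbinol
Conditions: CrCl2 (4 equiv), NiCl2 (2 mol%), chiral N-[2-(4-isopropyl-4,5-dihydro-1,3-oxazol-2-yl)-6-methylphenyl]methanesulfonamide (4.4 equiv), Et3N (4.4 equiv), THF, rt
Reagents that add atoms: none
Why: Nozaki–Hiyama–Kishi reaction in which zerovalent nickel inserts into the C–I bond, transmetalation gives the alkenylchromium species (trivalent chromium) that adds 1,2 to the aldehyde, and the chiral sulfonamide–oxazoline ligand on chromium should set the new (S)-carbinol carbon (future C8) by reagent control.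

Step 14
Reactants: 20 (S)-bis-allylic carbinol
Product: 21 bis-silyl ether
Conditions: TBSOTf (1.2 equiv), 2,6-lutidine, CH2Cl2, −78 °C
Reagents that add atoms: tert-butyldimethylsilyl triflate, CC(C)(C)[Si](C)(C)OS(=O)(=O)C(F)(F)F
Why: Silylation of the secondary alcohol with a silyl triflate and a hindered base at low temperature, which should be faster than enol silylation of the ketones; the stereocentre is retained.

Step 15
Reactants: 21 bis-silyl ether
Product: 22 primary alcohol
Conditions: HF·pyridine, pyridine, THF, 0 °C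
Reagents that add atoms: none
Why: Fluoride-mediated desilylation that distinguishes the unhindered primary silyl ether from the hindered secondary bis-allylic one.

Step 16
Reactants: 22 primary alcohol
Product: 23 dienone aldehyde
Conditions: DMP (1.3 equiv), CH2Cl2, 0 °C; used without chromatography
Reagents that add atoms: none
Why: Dess–Martin oxidation of the primary alcohol under non-basic conditions, so that the β,γ-unsaturated aldehyde should not isomerise into conjugation.

Step 17
Reactants: 23 dienone aldehyde
Product: 25 trans-decalin carbinol, via samarium enolate 24 (not isolated)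
Conditions: SmI2 (2.2 equiv), t-BuOH (3 equiv), HMPA (8 equiv), THF, −78 °C; then aqueous NH4Cl
Reagents that add atoms: none
Why: SmI2 reduces the aldehyde to a samarium ketyl radical that adds to C4a, the β-carbon of the C1(=O)–C8a=C4a enone unit, and a second electron transfer gives the samarium enolate 24, which t-BuOH protonates at C8a. The closest known reaction type is the SmI2-mediated ketyl–olefin cyclisation of aldehydes onto cyclohexa-2,5-dienones. Ring A is closed in the 6-endo-trig mode, which should win over 5-exo attack because the 5-exo position (C8a) is the electron-rich α-carbon of the enone and would become quaternary. C4a is controlled by the C8 silyloxy stereocentre, which sits pseudo-axial in the chair-like transition state to avoid allylic strain with the C1 carbonyl and the C7 methylidene group and so places the chain on the face of ring B that carries the C4 methyl group, opposite the bulkier acyl substituent; C5 is controlled by the equatorial position of the samarium-bound oxygen, away from the axial C4 methyl group and within reach of the C4 acyl carbonyl for chelation; C8a is controlled by protonation anti to the axial silyloxy group, which gives the more stable trans ring fusion. The step needs chemoselective reduction of the aldehyde beside the dienone and the saturated ketone, secured by the electron-rich, fully substituted 2-benzyloxy dienone and the hindered neopentyl ketone, and it needs protonation of the enolate to outrun β-elimination of the C8 silyloxy group, secured by the proton source present at −78 °C.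

Step 18
Reactants: 25 trans-decalin carbinol
Product: 26 C8 silyl ether of the target
Conditions: H2 (1 atm), Pd/C (10%), EtOAc, rt
Reagents that add atoms: none
Why: Heterogeneous hydrogenation and hydrogenolysis over palladium cleave both benzyl ethers, saturate the side-chain alkene and reduce the methylidene group from the face opposite the axial C8 silyloxy group, which should place the new C7 methyl group equatorial (7S), while the tetrasubstituted enol double bond of the diosphenol should stay intact.

Step 19
Reactants: 26 C8 silyl ether of the target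
Product: 27 CNP0234794.3
Conditions: HF·pyridine, MeCN, 0 °C to rt
Reagents that add atoms: none
Why: Fluoride-mediated cleavage of the last silyl ether under mildly acidic conditions that the β-hydroxy ketone and the diosphenol should tolerate; no stereocentre is affected.

Compound list
1 | (E)-oct-2-en-4-one | C/C=C/C(=O)CCCC | starting material
2 | (2E,4R)-oct-2-en-4-ol | CCCC[C@@H](O)/C=C/C | intermediate
3 | (E)-N,N-dimethyl-3-[(tert-butyldimethylsilyl)oxy]buta-1,3-dien-1-amine | C=C(O[Si](C)(C)C(C)(C)C)/C=C/N(C)C | starting material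
4 | methacrolein (2-methylprop-2-enal) | CC(=C)C=O | starting material
5 | (1S)-2-(dimethylamino)-1-methyl-4-[(tert-butyldimethylsilyl)oxy]cyclohex-3-ene-1-carbaldehyde (amino carbon not defined) | C1CC(O[Si](C)(C)C(C)(C)C)=CC(N(C)C)[C@@]1(C)C=O | intermediate
6 | bromomagnesium alkoxide of the vinyl adduct of 5 | C1CC(O[Si](C)(C)C(C)(C)C)=CC(N(C)C)[C@@]1(C)C(O[Mg]Br)C=C | intermediate
7 | (4S)-4-(1-hydroxyprop-2-en-1-yl)-4-methylcyclohex-2-en-1-one (both carbinol epimers) | C1CC(=O)C=C[C@@]1(C)C(O)C=C | intermediate
8 | (4S)-4-methyl-4-(prop-2-enoyl)cyclohex-2-en-1-one | C1CC(=O)C=C[C@@]1(C)C(=O)C=C | intermediate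
9 | (4S)-4-[3-(benzyloxy)propanoyl]-4-methylcyclohex-2-en-1-one | C1CC(=O)C=C[C@@]1(C)C(=O)CCOCc2ccccc2 | intermediate
10 | (5S)-5-[3-(benzyloxy)propanoyl]-5-methyl-2-oxocyclohex-3-en-1-yl acetate (epimers at C1) | C1C(OC(C)=O)C(=O)C=C[C@@]1(C)C(=O)CCOCc2ccccc2 | intermediate
11 | (4S)-4-[3-(benzyloxy)propanoyl]-6-hydroxy-4-methylcyclohex-2-en-1-one (epimers at C6) | C1C(O)C(=O)C=C[C@@]1(C)C(=O)CCOCc2ccccc2 | intermediate
12 | (4R)-4-[3-(benzyloxy)propanoyl]-2-hydroxy-4-methylcyclohexa-2,5-dien-1-one | C1=C(O)C(=O)C=C[C@@]1(C)C(=O)CCOCc2ccccc2 | intermediate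
13 | (4R)-4-[3-(benzyloxy)propanoyl]-4-methyl-2-{[(2E,4S)-oct-2-en-4-yl]oxy}cyclohexa-2,5-dien-1-one | C1=C(O[C@@H](CCCC)/C=C/C)C(=O)C=C[C@@]1(C)C(=O)CCOCc2ccccc2 | intermediate
14 | (4R)-4-[3-(benzyloxy)propanoyl]-4-methyl-3-[(2R,3E)-oct-3-en-2-yl]cyclohex-5-ene-1,2-dione (C3 not defined) | CCCC/C=C/[C@@H](C)C1C(=O)C(=O)C=C[C@@]1(C)C(=O)CCOCc2ccccc2 | intermediate
15 | (4R)-4-[3-(benzyloxy)propanoyl]-2-hydroxy-4-methyl-3-[(2R,3E)-oct-3-en-2-yl]cyclohexa-2,5-dien-1-one | CCCC/C=C/[C@@H](C)C1=C(O)C(=O)C=C[C@@]1(C)C(=O)CCOCc2ccccc2 | intermediate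
16 | (4R)-2-(benzyloxy)-4-[3-(benzyloxy)propanoyl]-4-methyl-3-[(2R,3E)-oct-3-en-2-yl]cyclohexa-2,5-dien-1-one | CCCC/C=C/[C@@H](C)C1=C(OCc2ccccc2)C(=O)C=C[C@@]1(C)C(=O)CCOCc3ccccc3 | intermediate
17 | (4R)-2-(benzyloxy)-4-[3-(benzyloxy)propanoyl]-6-iodo-4-methyl-3-[(2R,3E)-oct-3-en-2-yl]cyclohexa-2,5-dien-1-one | CCCC/C=C/[C@@H](C)C1=C(OCc2ccccc2)C(=O)C(I)=C[C@@]1(C)C(=O)CCOCc3ccccc3 | intermediate
18 | 4-[(tert-butyldimethylsilyl)oxy]butanal | O=CCCCO[Si](C)(C)C(C)(C)C | starting material
19 | 4-[(tert-butyldimethylsilyl)oxy]-2-methylidenebutanal | O=CC(=C)CCO[Si](C)(C)C(C)(C)C | intermediate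
20 | (4R)-2-(benzyloxy)-4-[3-(benzyloxy)propanoyl]-6-{(1S)-4-[(tert-butyldimethylsilyl)oxy]-1-hydroxy-2-methylidenebutyl}-4-methyl-3-[(2R,3E)-oct-3-en-2-yl]cyclohexa-2,5-dien-1-one | CCCC/C=C/[C@@H](C)C1=C(OCc2ccccc2)C(=O)C(=C[C@@]1(C)C(=O)CCOCc3ccccc3)[C@@H](O)C(=C)CCO[Si](C)(C)C(C)(C)C | intermediate
21 | (4R)-2-(benzyloxy)-4-[3-(benzyloxy)propanoyl]-6-{(1S)-1,4-bis[(tert-butyldimethylsilyl)oxy]-2-methylidenebutyl}-4-methyl-3-[(2R,3E)-oct-3-en-2-yl]cyclohexa-2,5-dien-1-one | CCCC/C=C/[C@@H](C)C1=C(OCc2ccccc2)C(=O)C(=C[C@@]1(C)C(=O)CCOCc3ccccc3)[C@@H](O[Si](C)(C)C(C)(C)C)C(=C)CCO[Si](C)(C)C(C)(C)C | intermediate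
22 | (4R)-2-(benzyloxy)-4-[3-(benzyloxy)propanoyl]-6-{(1S)-1-[(tert-butyldimethylsilyl)oxy]-4-hydroxy-2-methylidenebutyl}-4-methyl-3-[(2R,3E)-oct-3-en-2-yl]cyclohexa-2,5-dien-1-one | CCCC/C=C/[C@@H](C)C1=C(OCc2ccccc2)C(=O)C(=C[C@@]1(C)C(=O)CCOCc3ccccc3)[C@@H](O[Si](C)(C)C(C)(C)C)C(=C)CCO | intermediate
23 | (4R)-2-(benzyloxy)-4-[3-(benzyloxy)propanoyl]-6-{(1S)-1-[(tert-butyldimethylsilyl)oxy]-2-methylidene-4-oxobutyl}-4-methyl-3-[(2R,3E)-oct-3-en-2-yl]cyclohexa-2,5-dien-1-one | CCCC/C=C/[C@@H](C)C1=C(OCc2ccccc2)C(=O)C(=C[C@@]1(C)C(=O)CCOCc3ccccc3)[C@@H](O[Si](C)(C)C(C)(C)C)C(=C)CC=O | intermediate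
24 | bis(diiodosamarium) derivative of 25: C1–C8a enolate and C5 alkoxide (trivalent samarium) | CCCC/C=C/[C@@H](C)C1=C(OCc2ccccc2)C(O[Sm](I)I)=C3[C@@H](O[Si](C)(C)C(C)(C)C)C(=C)C[C@@H](O[Sm](I)I)[C@@H]3[C@@]1(C)C(=O)CCOCc4ccccc4 | intermediate
25 | (4R,4aS,5R,8R,8aR)-2-(benzyloxy)-4-[3-(benzyloxy)propanoyl]-8-[(tert-butyldimethylsilyl)oxy]-5-hydroxy-4-methyl-7-methylidene-3-[(2R,3E)-oct-3-en-2-yl]-4a,5,6,7,8,8a-hexahydronaphthalen-1(4H)-one | CCCC/C=C/[C@@H](C)C1=C(OCc2ccccc2)C(=O)[C@H]3[C@@H](O[Si](C)(C)C(C)(C)C)C(=C)C[C@@H](O)[C@@H]3[C@@]1(C)C(=O)CCOCc4ccccc4 | intermediate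
26 | (4R,4aS,5R,7S,8S,8aR)-8-[(tert-butyldimethylsilyl)oxy]-2,5-dihydroxy-4-(3-hydroxypropanoyl)-4,7-dimethyl-3-[(2R)-octan-2-yl]-4a,5,6,7,8,8a-hexahydronaphthalen-1(4H)-one | CCCCCC[C@@H](C)C1=C(O)C(=O)[C@H]2[C@@H](O[Si](C)(C)C(C)(C)C)[C@@H](C)C[C@@H](O)[C@@H]2[C@@]1(C)C(=O)CCO | intermediate
27 | CNP0234794.3, (4R,4aS,5R,7S,8S,8aR)-2,5,8-trihydroxy-4-(3-hydroxypropanoyl)-4,7-dimethyl-3-[(2R)-octan-2-yl]-4a,5,6,7,8,8a-hexahydronaphthalen-1(4H)-one | CCCCCC[C@@H](C)C1=C(O)C(=O)[C@H]2[C@@H](O)[C@@H](C)C[C@@H](O)[C@@H]2[C@@]1(C)C(=O)CCO | target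

Total step count: 19 steps. Longest linear sequence: 17 steps (steps 2 to 11 and 13 to 19, from methacrolein and the aminosiloxydiene).

Steps most likely to fail

Step 17: the 6-endo ketyl addition may be outrun by pinacol-type dimerisation of the ketyl, by electron transfer to the dienone with loss of the acyl group and aromatisation, or by β-elimination of the silyloxy group from the samarium enolate. The fallback sets out from 23 and replaces the reductive ketyl generation by a neutral radical chain. Addition of PhSeSiMe3 (catalytic ZnI2, CH2Cl2) to the aldehyde should give the O-trimethylsilyl hemiselenoacetal F1. Slow addition of Bu3SnH with AIBN in benzene at 80 °C should generate the α-silyloxy radical, which closes ring A in the same 6-endo mode under the same substrate control and gives the C5 trimethylsilyl ether F2. Methanolysis (K2CO3, MeOH, 0 °C) removes the trimethylsilyl group and the route is rejoined at 25.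

Step 13: facial selectivity at the new carbinol carbon may be poor, because the stereocentres of 17 are remote and the ligand has to impose all of the control. The fallback sets out from 17 and 19: the coupling is run without the chiral ligand (CrCl2, NiCl2 2 mol%, DMSO), and the two carbinol epimers are separated. The unwanted (1R)-carbinol F3 is inverted by a Mitsunobu reaction with 4-nitrobenzoic acid (PPh3, DIAD) to the 4-nitrobenzoate F4, and methanolysis (K2CO3, MeOH) returns the route to 20.

Step 18: hydrogen may be delivered to the wrong face of the methylidene group, through hydroxyl-assisted adsorption or through double-bond migration on palladium before reduction, which would erode the configuration at C7. The fallback sets out from 25 and reduces the 1,1-disubstituted alkene first by radical hydrogen-atom transfer under thermodynamic control (Mn(dpm)3 with dpm = 2,2,6,6-tetramethylheptane-3,5-dionate, trivalent manganese; PhSiH3, t-BuOOH, i-PrOH, rt). This should give the equatorial 7-methyl compound F5 with the benzyl ethers and the side-chain alkene intact; H2 over Pd/C then completes the reduction and debenzylation and the route is rejoined at 26.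

Further compounds
F1 | step 17 | O-trimethylsilyl hemiselenoacetal of 23 (selenoacetal carbon not defined) | CCCC/C=C/[C@@H](C)C1=C(OCc2ccccc2)C(=O)C(=C[C@@]1(C)C(=O)CCOCc3ccccc3)[C@@H](O[Si](C)(C)C(C)(C)C)C(=C)CC(O[Si](C)(C)C)[Se]c4ccccc4
F2 | step 17 | C5 trimethylsilyl ether of 25 | CCCC/C=C/[C@@H](C)C1=C(OCc2ccccc2)C(=O)[C@H]3[C@@H](O[Si](C)(C)C(C)(C)C)C(=C)C[C@@H](O[Si](C)(C)C)[C@@H]3[C@@]1(C)C(=O)CCOCc4ccccc4
F3 | step 13 | (1R)-carbinol epimer of 20 | CCCC/C=C/[C@@H](C)C1=C(OCc2ccccc2)C(=O)C(=C[C@@]1(C)C(=O)CCOCc3ccccc3)[C@H](O)C(=C)CCO[Si](C)(C)C(C)(C)C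
F4 | step 13 | 4-nitrobenzoate of 20 | CCCC/C=C/[C@@H](C)C1=C(OCc2ccccc2)C(=O)C(=C[C@@]1(C)C(=O)CCOCc3ccccc3)[C@@H](OC(=O)c4ccc(cc4)[N+](=O)[O-])C(=C)CCO[Si](C)(C)C(C)(C)C
F5 | step 18 | (7S)-7-methyl analogue of 25 (methylidene reduced, benzyl ethers and side-chain alkene intact) | CCCC/C=C/[C@@H](C)C1=C(OCc2ccccc2)C(=O)[C@H]3[C@@H](O[Si](C)(C)C(C)(C)C)[C@@H](C)C[C@@H](O)[C@@H]3[C@@]1(C)C(=O)CCOCc4ccccc4
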